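## The problem

Dielsianone (17) is an achiral benzil. A 4-methoxybenzoyl group and a second carbonyl join the anisyl ring to C6 of a 2,2-dimethyl-2H-chromene. Its benzene ring (ring B) is pentasubstituted: O1 at C8a, OMe at C8, H at C7, the diketone carbon at C6, a free OH at C5 and the styrenic C4 at C4a.

There is no stereocentre to set, so the task is regiochemical. Two para oxygens must be told apart (C5–OH free, C8–OMe methylated), the only ring hydrogen must sit at C7, and the acyl carbon must enter at C6.

Three groups are fragile:
- The 1,2-diketone is exposed to base (benzilic rearrangement) and, with the free ortho hydroxyl, to ring-chain tautomerism.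
- The C3=C4 bond is an electron-rich styrene that oxidants attack and acids dimerise.
- Any free 4-methoxyphenol is easily oxidised to the quinone until it is acylated or hydrogen-bonded.

Both the alkene and the diketone are therefore best carried in latent form through ring construction, and the diketone-forming oxidant should meet neither the alkene nor a free phenol.

The enabling feature is that ring B is a 4-methoxyphenol fused through C4a–C8a to the pyran (ring C), with H at C7 and carbon at C6. This is the substitution pattern a Fischer carbene, a terminal alkyne and CO write onto a new benzene ring. The carbene carbon becomes C8–OMe, the CO becomes C5–OH, the alkyne CH becomes C7 and its substituted carbon C6, and the alkenyl carbons of the carbene become C8a and C4a.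

The only sp3 stereocentre ever carried (C4 of the chroman intermediates) is racemic and is erased at the end; it controls nothing.

## Retrosynthesis

**17 ⇒ 16 ⇒ 15 (unmasking).** The phenol is retraced to its acetate 16, and the C3=C4 π bond to a C4–O silyl ether plus a C3–H in 15. Carrying the alkene itself is not an option: a 2H-pyranyl carbene would be a dienyl ether prone to electrocyclic ring opening, and the styrene would not survive the alkyne oxidation. Late dehydrogenation of a C4-unfunctionalised chroman is unattractive on a ring deactivated by the acyl group. The forward step needs ionisation at C4, which the ortho oxygen O1 assists, and proton loss can only occur toward C3 because C4a carries no hydrogen.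

**15 ⇒ 14 (diketone from alkyne).** Both C=O bonds are retraced to the C≡C bond of a diarylalkyne. An alkyne tolerates organolithium and carbene chemistry where a diketone would not, and it reduces the C6 substituent to a single sp carbon. The neighbouring option, acylating C6 after ring formation, would need a Friedel–Crafts reaction on an acid-labile, polyoxygenated ring. The forward reaction must oxidise the triple bond with the ortho phenol masked (acetate 14) so that the oxygen cannot close onto the activated alkyne.

**14 ⇒ 8 + 12 (ring B).** Cutting C8–C7, C6–C5 and C5–C4a dissolves ring B into the Cr(CO)5 carbene 8, the terminal diyne 12 and one CO ligand. Against stepwise substitution of a preformed hydroquinone, this cut sets the OH/OMe differentiation and the C7-H/C6-C placement by mechanism. The precursors are a monocyclic dihydropyran and a linear diyne. The forward reaction has to be chemoselective for the terminal triple bond and regioselective in the insertion.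

**8 ⇒ 5 ⇒ 4 ⇒ 3 ⇒ 1 (carbene).** The bond from the carbene carbon to C6 of the pyran is cut to the vinyllithium of 5 and a CO of Cr(CO)6; the O-methyl group comes from MeOTf. Silyl ether 5 comes from allylic alcohol 4, 4 from enone 3, and 3 from commercial pyranone 1 by desaturation. The C4 oxygen is protected as a triisopropylsilyl ether rather than tert-butyldimethylsilyl, because the latter offers Si–CH3 protons to t-BuLi. The lithiation must occur at the vinylic carbon alpha to the ring oxygen, as it does in silyl-protected glycals.

**12 ⇒ 11 ⇒ 9 + 10 (diyne).** The central C(sp)–C(sp) bond is cut to 4-ethynylanisole 9 and the silyl bromoalkyne 10. The silyl cap of 11 is removed only just before use, because the terminal arylbutadiyne is the least stable compound of the route.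

## Roads not taken

**Alternative 1:** Alder–Rickert benzannulation.
- Cut: C8–C7 and C5–C6, between the cyclohexadiene 1,4-dimethoxy-2-(3-methylbut-2-en-1-yl)-3-(trimethylsilyloxy)cyclohexa-1,3-diene A2 and the ynone 1-(4-methoxyphenyl)but-3-yn-2-one A3.
- Forward step: a [4+2] addition gives a bicyclo[2.2.2]octadiene whose two-carbon bridge is then expelled thermally, giving 1-[2,5-dimethoxy-3-(3-methylbut-2-en-1-yl)-4-(trimethylsilyloxy)phenyl]-2-(4-methoxyphenyl)ethan-1-one A1.
- Merits: metal-free; all six ring B substituents and the C6–C(=O) bond arrive in one thermal operation.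
- Weak points:
  - A1 is a deoxybenzoin, so a benzylic oxidation is still owed.
  - The C5 oxygen emerges as a methyl ether and must be demethylated selectively.
  - Ring C is absent and must be closed oxidatively from the prenyl phenol, so at least four operations follow, each with a chemoselectivity question around the prenyl or chromene alkene.
  - A2 is substituted at both diene termini, so it is slow to react and laborious to make. The two terminal methoxy groups cancel electronically, so regiochemistry rests on silyloxy against alkyl.
  - A3 has a doubly activated methylene next to a terminal ynone and may not survive extrusion temperatures.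
- Comparison: this road is better in avoiding stoichiometric chromium and a labile diyne. The chosen plan sets against that an annulation that already contains ring C, differentiates OH from OMe by mechanism, and leaves three steps to the target.

**Alternative 2:** Petasis alkenyl transfer with oxa-6π closure.
- Cut: O1–C2 and C3–C4 of ring C.
- Forward step: 2-hydroxy-3,6-dimethoxybenzaldehyde A5, (2-methylprop-1-en-1-yl)boronic acid A6 and dibenzylamine A7 condense. Alkenyl transfer to the iminium carbon and amine loss give an ortho-quinone methide, which closes to 5,8-dimethoxy-2,2-dimethyl-2H-chromene A4.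
- Merits: a single, mild, nearly catalytic step to the chromene; overall this is probably the shortest road.
- Weak points: A4 is only the bare core. Both para oxygens are methyl ethers and C6 is unsubstituted. The C6–C bond would then be made by Friedel–Crafts acylation on an acid-labile chromene whose C3 and C7 are also nucleophilic. The C5 ether must be cleaved selectively and the side chain brought to the diketone level.
- Comparison: if the late acylation and demethylation behaved, this road would be shorter than the ten steps proposed here. The chosen plan sets against it that no substituent is introduced onto a finished, sensitive chromene and that no regiochemical question is left open after ring B is formed.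

**Alternative 3:** Isocyanide linchpin.
- Cut: C6–C(=O) and C(=O)–C(=O).
- Forward step: 8-methoxy-5-(methoxymethoxy)-2,2-dimethyl-2H-chromene A9 is lithiated at C6 and added to 2-isocyano-2,4,4-trimethylpentane A10. The lithium aldimine is acylated in the same flask by 4-methoxybenzoyl chloride A11 to give 2-[8-methoxy-5-(methoxymethoxy)-2,2-dimethyl-2H-chromen-6-yl]-1-(4-methoxyphenyl)-2-[(2,4,4-trimethylpentan-2-yl)imino]ethan-1-one A8. Acid hydrolysis would then release the diketone and the phenol together.
- Merits: convergent; the diketone oxidation level is reached without any oxidant, so the alkene is never at risk.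
- Weak points:
  - A9 must first be made with its oxygens already differentiated, which is the central problem moved elsewhere.
  - Aryllithiums add to isocyanides less cleanly than alkyllithiums.
  - The electrophilic imino ketone can be attacked a second time.
  - Metalation must choose C6 over C7.
- Comparison: its endgame is shorter and redox-neutral, which is better than an oxidation step and stoichiometric chromium. The chosen plan sets against it that it constructs ring B with every substituent in place from a simple pyranone.

Key step: step 7

Remark: the C4 oxygen is carried as a triisopropylsilyl ether, and every intermediate with the C4 stereocentre is racemic; this is immaterial because C4 becomes sp2 in step 9.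

## Route

Step 1
Reactants: 1 2,2-dimethyltetrahydro-4H-pyran-4-one
Product: 3 2,2-dimethyl-2,3-dihydro-4H-pyran-4-one, via trimethylsilyl enol ether 2 (not isolated)
Conditions: LiN(iPr)2, Me3SiCl, THF, −78 °C; then Pd(OAc)2 (10 mol %), O2 (1 atm), DMSO, rt
Reagents that add atoms: none
Why: Saegusa–Ito oxidation: the amide base removes the less hindered C5 proton (C3 is flanked by the quaternary C2) and the crude enol ether 2 is dehydrogenated by divalent palladium with O2 as terminal oxidant. Because C2 is quaternary only the C5=C6 enone can form, so any regioisomeric enol ether simply reverts to 1.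

Step 2
Reactants: 3 2,2-dimethyl-2,3-dihydro-4H-pyran-4-one
Product: 4 2,2-dimethyl-3,4-dihydro-2H-pyran-4-ol (racemic)
Conditions: NaBH4, CeCl3·7H2O, MeOH, −78 to 0 °C
Reagents that add atoms: none
Why: Luche reduction: CeCl3 directs hydride to 1,2-addition at the vinylogous ester carbonyl, the standard entry to glycal-type allylic alcohols. The new C4 stereocentre forms racemic and is destroyed in step 9; the acid-sensitive, volatile alcohol is carried on crude.

Step 3
Reactants: 4 2,2-dimethyl-3,4-dihydro-2H-pyran-4-ol (racemic)
Product: 5 [(2,2-dimethyl-3,4-dihydro-2H-pyran-4-yl)oxy]triisopropylsilane (racemic)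
Conditions: iPr3SiCl, imidazole, DMAP (cat.), DMF, rt
Reagents that add atoms: chlorotriisopropylsilane, CC(C)[Si](Cl)(C(C)C)C(C)C
Why: Silylation of a secondary allylic alcohol under basic conditions that leave the enol ether untouched. The triisopropylsilyl group has no Si–CH3 protons for t-BuLi to remove in step 4 and resists silyl migration.

Step 4
Reactants: 5 [(2,2-dimethyl-3,4-dihydro-2H-pyran-4-yl)oxy]triisopropylsilane (racemic)
Product: 8 pentacarbonyl(methoxy{2,2-dimethyl-4-[(triisopropylsilyl)oxy]-3,4-dihydro-2H-pyran-6-yl}methylidene)chromium (racemic), via vinyllithium 6 (not isolated), via lithium acylchromate 7 (not isolated)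
Conditions: t-BuLi, THF, −78 to 0 °C; Cr(CO)6, THF, 0 °C to rt; then MeOTf, CH2Cl2, 0 °C
Reagents that add atoms: Cr(CO)6, O=C=[Cr](=C=O)(=C=O)(=C=O)(=C=O)=C=O; methyl trifluoromethanesulfonate, COS(=O)(=O)C(F)(F)F
Why: Fischer carbene synthesis: t-BuLi removes the vinylic C6 proton alpha to the ring oxygen, as in C1 lithiation of silyl-protected glycals; vinyllithium 6 adds to a CO ligand of Cr(CO)6 and acylchromate 7 is O-methylated. Excess t-BuLi is consumed by THF during the warm-up and does not reach Cr(CO)6.

Step 5
Reactants: 9 1-ethynyl-4-methoxybenzene; 10 (bromoethynyl)triisopropylsilane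
Product: 11 [(4-methoxyphenyl)buta-1,3-diyn-1-yl]triisopropylsilane
Conditions: CuCl (5 mol %), NH2OH·HCl, n-BuNH2, H2O/Et2O, 0 °C to rt
Reagents that add atoms: none
Why: Cadiot–Chodkiewicz coupling: the copper acetylide of 9 substitutes bromoalkyne 10 while NH2OH·HCl keeps copper monovalent and suppresses homocoupling. The silyl cap makes the diyne storable.

Step 6
Reactants: 11 [(4-methoxyphenyl)buta-1,3-diyn-1-yl]triisopropylsilane
Product: 12 1-(buta-1,3-diyn-1-yl)-4-methoxybenzene
Conditions: Bu4NF, THF, 0 °C
Reagents that add atoms: none
Why: Fluoride cleavage of the C(sp)–Si bond of an alkynylsilane. The terminal arylbutadiyne is kept as a cold solution and used at once in step 7.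

Step 7
Reactants: 8 pentacarbonyl(methoxy{2,2-dimethyl-4-[(triisopropylsilyl)oxy]-3,4-dihydro-2H-pyran-6-yl}methylidene)chromium (racemic); 12 1-(buta-1,3-diyn-1-yl)-4-methoxybenzene
Product: 14 8-methoxy-6-[(4-methoxyphenyl)ethynyl]-2,2-dimethyl-4-[(triisopropylsilyl)oxy]chroman-5-yl acetate (racemic), via phenol 13 (not isolated)
Conditions: 12 (1.5 equiv), THF, 55 °C, Ar; then Ac2O, Et3N, DMAP (cat.), rt; air, silica gel
Reagents that add atoms: acetic anhydride, CC(=O)OC(C)=O
Why: Dötz benzannulation: loss of one CO from 8 lets the terminal triple bond of 12 coordinate and insert into the Cr=C bond, a CO ligand then inserts to give a chromium-bound dienylketene, and 6π-electrocyclisation onto the pyran CH carbon followed by enolisation gives phenol 13, so that C8–C7, C6–C5 and C5–C4a form in one operation. The closest known reaction is the benzannulation of Cr(CO)5 alkenyl(alkoxy)carbenes derived from lithiated dihydropyrans and silyl-protected glycals with terminal alkynes, which gives 5-hydroxy-8-methoxychromans; conjugated diynes are known partners that react once, at the less hindered triple bond. Ring B closes as a six-membered carbocycle by electrocyclisation of the dienylketene (a formal [3+2+1] assembly) onto the existing ring C. No stereocentre is created, and C4 is carried through racemic. The step needs insertion regiochemistry, secured sterically: the unsubstituted alkyne carbon bonds to the carbene carbon, so H lands at C7 beside C8–OMe and the arylethynyl group at C6 beside the new hydroxyl. It needs chemoselectivity between the two triple bonds, secured by the accessibility of the terminal one and by the excess of diyne, which keeps the aryl-flanked alkyne of the product from competing. It needs phenol formation over CO-free cyclisation, which alkenyl chromium carbenes in THF favour. The oxidation-prone 4-methoxyphenol is acetylated in the same flask before air strips the chromium, which also masks the oxygen ortho to the alkyne for step 8.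

Step 8
Reactants: 14 8-methoxy-6-[(4-methoxyphenyl)ethynyl]-2,2-dimethyl-4-[(triisopropylsilyl)oxy]chroman-5-yl acetate (racemic)
Product: 15 8-methoxy-6-[2-(4-methoxyphenyl)-2-oxoacetyl]-2,2-dimethyl-4-[(triisopropylsilyl)oxy]chroman-5-yl acetate (racemic)
Conditions: PdCl2 (10 mol %), DMSO, 140 °C
Reagents that add atoms: dimethyl sulfoxide, CS(C)=O
Why: PdCl2-catalysed oxidation of a diarylalkyne to a benzil: divalent palladium activates the triple bond, DMSO delivers oxygen twice and leaves as Me2S. The phenol is masked as its acetate and no alkene is yet present; if the benzylic silyl ether ionised at this temperature the product would be 16, the next intermediate.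

Step 9
Reactants: 15 8-methoxy-6-[2-(4-methoxyphenyl)-2-oxoacetyl]-2,2-dimethyl-4-[(triisopropylsilyl)oxy]chroman-5-yl acetate (racemic)
Product: 16 8-methoxy-6-[2-(4-methoxyphenyl)-2-oxoacetyl]-2,2-dimethyl-2H-chromen-5-yl acetate
Conditions: TsOH·H2O (cat.), toluene, 80 °C
Reagents that add atoms: none
Why: Acid-promoted E1 elimination: the C4–O bond ionises to a benzylic cation stabilised by the ortho ring oxygen O1, and loss of a C3 proton gives the conjugated C3=C4 alkene. Protodesilylation to the chroman-4-ol followed by the classical TsOH chromanol dehydration passes through the same cation. The acetate and diketone lower the electron density of the chromene and guard it against acid-induced dimerisation.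

Step 10
Reactants: 16 8-methoxy-6-[2-(4-methoxyphenyl)-2-oxoacetyl]-2,2-dimethyl-2H-chromen-5-yl acetate
Product: 17 Dielsianone, 1-(5-hydroxy-8-methoxy-2,2-dimethyl-2H-chromen-6-yl)-2-(4-methoxyphenyl)ethane-1,2-dione
Conditions: K2CO3 (cat.), MeOH, 0 °C; NH4Cl quench
Reagents that add atoms: none
Why: Base-catalysed transesterification of an aryl acetate, which at 0 °C should be much faster than attack on the diketone. Brief exposure and a mildly acidic quench avoid benzilic ester rearrangement, and the liberated phenol is held by a hydrogen bond to the C6 carbonyl.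

## Compound list

1 | 2,2-dimethyltetrahydro-4H-pyran-4-one | CC1(C)CC(=O)CCO1 | starting material
2 | trimethyl[(2,2-dimethyl-3,6-dihydro-2H-pyran-4-yl)oxy]silane | CC1(C)CC(O[Si](C)(C)C)=CCO1 | intermediate
3 | 2,2-dimethyl-2,3-dihydro-4H-pyran-4-one | CC1(C)CC(=O)C=CO1 | intermediate
4 | 2,2-dimethyl-3,4-dihydro-2H-pyran-4-ol (racemic) | CC1(C)CC(O)C=CO1 | intermediate
5 | [(2,2-dimethyl-3,4-dihydro-2H-pyran-4-yl)oxy]triisopropylsilane (racemic) | CC1(C)CC(O[Si](C(C)C)(C(C)C)C(C)C)C=CO1 | intermediate
6 | {2,2-dimethyl-4-[(triisopropylsilyl)oxy]-3,4-dihydro-2H-pyran-6-yl}lithium (racemic) | [Li]C1=CC(O[Si](C(C)C)(C(C)C)C(C)C)CC(C)(C)O1 | intermediate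
7 | lithium pentacarbonyl({2,2-dimethyl-4-[(triisopropylsilyl)oxy]-3,4-dihydro-2H-pyran-6-yl}carbonyl)chromate (racemic) | [Li+].[O-]C(=[Cr](=C=O)(=C=O)(=C=O)(=C=O)=C=O)C1=CC(O[Si](C(C)C)(C(C)C)C(C)C)CC(C)(C)O1 | intermediate
8 | pentacarbonyl(methoxy{2,2-dimethyl-4-[(triisopropylsilyl)oxy]-3,4-dihydro-2H-pyran-6-yl}methylidene)chromium (racemic) | COC(=[Cr](=C=O)(=C=O)(=C=O)(=C=O)=C=O)C1=CC(O[Si](C(C)C)(C(C)C)C(C)C)CC(C)(C)O1 | intermediate
9 | 1-ethynyl-4-methoxybenzene | COc1ccc(C#C)cc1 | starting material
10 | (bromoethynyl)triisopropylsilane | CC(C)[Si](C#CBr)(C(C)C)C(C)C | starting material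
11 | [(4-methoxyphenyl)buta-1,3-diyn-1-yl]triisopropylsilane | COc1ccc(C#CC#C[Si](C(C)C)(C(C)C)C(C)C)cc1 | intermediate
12 | 1-(buta-1,3-diyn-1-yl)-4-methoxybenzene | COc1ccc(C#CC#C)cc1 | intermediate
13 | 8-methoxy-6-[(4-methoxyphenyl)ethynyl]-2,2-dimethyl-4-[(triisopropylsilyl)oxy]chroman-5-ol (racemic) | COc1ccc(C#Cc2cc(OC)c3OC(C)(C)CC(O[Si](C(C)C)(C(C)C)C(C)C)c3c2O)cc1 | intermediate
14 | 8-methoxy-6-[(4-methoxyphenyl)ethynyl]-2,2-dimethyl-4-[(triisopropylsilyl)oxy]chroman-5-yl acetate (racemic) | COc1ccc(C#Cc2cc(OC)c3OC(C)(C)CC(O[Si](C(C)C)(C(C)C)C(C)C)c3c2OC(C)=O)cc1 | intermediate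
15 | 8-methoxy-6-[2-(4-methoxyphenyl)-2-oxoacetyl]-2,2-dimethyl-4-[(triisopropylsilyl)oxy]chroman-5-yl acetate (racemic) | COc1ccc(C(=O)C(=O)c2cc(OC)c3OC(C)(C)CC(O[Si](C(C)C)(C(C)C)C(C)C)c3c2OC(C)=O)cc1 | intermediate
16 | 8-methoxy-6-[2-(4-methoxyphenyl)-2-oxoacetyl]-2,2-dimethyl-2H-chromen-5-yl acetate | COc1ccc(C(=O)C(=O)c2cc(OC)c3OC(C)(C)C=Cc3c2OC(C)=O)cc1 | intermediate
17 | Dielsianone, 1-(5-hydroxy-8-methoxy-2,2-dimethyl-2H-chromen-6-yl)-2-(4-methoxyphenyl)ethane-1,2-dione | COc1ccc(C(=O)C(=O)c2cc(OC)c3c(c2O)C=CC(C)(C)O3)cc1 | target

## Step count and least certain steps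

Total step count: 10. Longest linear sequence: 8 steps (steps 1, 2, 3, 4, 7, 8, 9, 10); steps 5 and 6 form the two-step diyne branch.

**Step 7 (key step).** The most likely failure is loss of the terminal diyne by oligomerisation or by repeated alkyne insertion before CO insertion, aggravated by its thermal lability at 55 °C. Insertion at the internal triple bond is less likely. The fallback keeps the benzannulation but changes the alkyne and the latent diketone. It sets out from 8, which is heated under the same conditions with the stable conjugated enyne 1-[(E)-but-1-en-3-yn-1-yl]-4-methoxybenzene F1 (one Ohira–Bestmann homologation from the commercial cinnamaldehyde bearing the same aryl group). The same in-flask acetylation gives the stilbene 8-methoxy-6-[(E)-2-(4-methoxyphenyl)ethenyl]-2,2-dimethyl-4-[(triisopropylsilyl)oxy]chroman-5-yl acetate F2. Dihydroxylation (OsO4 cat., N-methylmorpholine N-oxide, acetone/H2O) gives the threo diol 6-[(1R*,2R*)-1,2-dihydroxy-2-(4-methoxyphenyl)ethyl]-8-methoxy-2,2-dimethyl-4-[(triisopropylsilyl)oxy]chroman-5-yl acetate F3. Swern oxidation of both carbinols returns to the route at 15.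

**Step 4.** Metalation may be incomplete or misdirected (removal of the allylic C4 proton, or silyl migration from oxygen to C6), and the acylchromate may be lost during alkylation, leaving an impure, air-sensitive carbene. The fallback sets out from 5. It is lithiated with excess t-BuLi and quenched with Bu3SnCl to give tributyl{2,2-dimethyl-4-[(triisopropylsilyl)oxy]-3,4-dihydro-2H-pyran-6-yl}stannane F4, which can be purified and stored. Tin–lithium exchange with one equivalent of n-BuLi at −78 °C then delivers vinyllithium of defined titre, returning to the route at 6.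

**Step 8.** The acetate carbonyl oxygen, or phenol oxygen freed by acetate loss at 140 °C, may attack the palladium-activated alkyne and lead to cyclised benzofuran-type material; the diketone may also be cleaved oxidatively. The fallback avoids alkyne activation altogether. It sets out from 14: semihydrogenation (H2, Pd/CaCO3 poisoned with Pb(OAc)2, quinoline) gives 8-methoxy-6-[(Z)-2-(4-methoxyphenyl)ethenyl]-2,2-dimethyl-4-[(triisopropylsilyl)oxy]chroman-5-yl acetate F5. Dihydroxylation with OsO4 and N-methylmorpholine N-oxide gives the erythro diol 6-[(1R*,2S*)-1,2-dihydroxy-2-(4-methoxyphenyl)ethyl]-8-methoxy-2,2-dimethyl-4-[(triisopropylsilyl)oxy]chroman-5-yl acetate F6. Swern oxidation returns to the route at 15.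

**Step 9.** The hindered triisopropylsilyl ether may ionise too slowly, and the acid strength then required may cause acetyl migration or oligomerisation of the chromene. The fallback separates the two events and removes the acid. It sets out from 15: buffered fluoride (HF·pyridine, pyridine, THF) gives 4-hydroxy-8-methoxy-6-[2-(4-methoxyphenyl)-2-oxoacetyl]-2,2-dimethylchroman-5-yl acetate F7. This is dehydrated by syn-elimination of its sulfamate with the Burgess reagent in warm benzene, returning to the route at 16.

## Further compounds

F1 | step 7 | 1-[(E)-but-1-en-3-yn-1-yl]-4-methoxybenzene | COc1ccc(/C=C/C#C)cc1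
F2 | step 7 | 8-methoxy-6-[(E)-2-(4-methoxyphenyl)ethenyl]-2,2-dimethyl-4-[(triisopropylsilyl)oxy]chroman-5-yl acetate (racemic) | COc1ccc(/C=C/c2cc(OC)c3OC(C)(C)CC(O[Si](C(C)C)(C(C)C)C(C)C)c3c2OC(C)=O)cc1
F3 | step 7 | 6-[(1R*,2R*)-1,2-dihydroxy-2-(4-methoxyphenyl)ethyl]-8-methoxy-2,2-dimethyl-4-[(triisopropylsilyl)oxy]chroman-5-yl acetate (racemic, both C4 epimers) | COc1ccc([C@@H](O)[C@H](O)c2cc(OC)c3OC(C)(C)CC(O[Si](C(C)C)(C(C)C)C(C)C)c3c2OC(C)=O)cc1
F4 | step 4 | tributyl{2,2-dimethyl-4-[(triisopropylsilyl)oxy]-3,4-dihydro-2H-pyran-6-yl}stannane (racemic) | CCCC[Sn](CCCC)(CCCC)C1=CC(O[Si](C(C)C)(C(C)C)C(C)C)CC(C)(C)O1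
F5 | step 8 | 8-methoxy-6-[(Z)-2-(4-methoxyphenyl)ethenyl]-2,2-dimethyl-4-[(triisopropylsilyl)oxy]chroman-5-yl acetate (racemic) | COc1ccc(/C=C\c2cc(OC)c3OC(C)(C)CC(O[Si](C(C)C)(C(C)C)C(C)C)c3c2OC(C)=O)cc1
F6 | step 8 | 6-[(1R*,2S*)-1,2-dihydroxy-2-(4-methoxyphenyl)ethyl]-8-methoxy-2,2-dimethyl-4-[(triisopropylsilyl)oxy]chroman-5-yl acetate (racemic, both C4 epimers) | COc1ccc([C@@H](O)[C@@H](O)c2cc(OC)c3OC(C)(C)CC(O[Si](C(C)C)(C(C)C)C(C)C)c3c2OC(C)=O)cc1
F7 | step 9 | 4-hydroxy-8-methoxy-6-[2-(4-methoxyphenyl)-2-oxoacetyl]-2,2-dimethylchroman-5-yl acetate (racemic) | COc1ccc(C(=O)C(=O)c2cc(OC)c3OC(C)(C)CC(O)c3c2OC(C)=O)cc1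
A1 | alternative 1 | 1-[2,5-dimethoxy-3-(3-methylbut-2-en-1-yl)-4-(trimethylsilyloxy)phenyl]-2-(4-methoxyphenyl)ethan-1-one | COc1ccc(CC(=O)c2cc(OC)c(O[Si](C)(C)C)c(CC=C(C)C)c2OC)cc1
A2 | alternative 1 | 1,4-dimethoxy-2-(3-methylbut-2-en-1-yl)-3-(trimethylsilyloxy)cyclohexa-1,3-diene | COC1=C(O[Si](C)(C)C)C(CC=C(C)C)=C(OC)CC1
A3 | alternative 1 | 1-(4-methoxyphenyl)but-3-yn-2-one | COc1ccc(CC(=O)C#C)cc1
A4 | alternative 2 | 5,8-dimethoxy-2,2-dimethyl-2H-chromene | COc1ccc(OC)c2C=CC(C)(C)Oc12
A5 | alternative 2 | 2-hydroxy-3,6-dimethoxybenzaldehyde | COc1ccc(OC)c(C=O)c1O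
A6 | alternative 2 | (2-methylprop-1-en-1-yl)boronic acid | CC(C)=CB(O)O
A7 | alternative 2 | dibenzylamine | C(NCc1ccccc1)c1ccccc1
A8 | alternative 3 | 2-[8-methoxy-5-(methoxymethoxy)-2,2-dimethyl-2H-chromen-6-yl]-1-(4-methoxyphenyl)-2-[(2,4,4-trimethylpentan-2-yl)imino]ethan-1-one | COc1ccc(C(=O)C(=NC(C)(C)CC(C)(C)C)c2cc(OC)c3OC(C)(C)C=Cc3c2OCOC)cc1
A9 | alternative 3 | 8-methoxy-5-(methoxymethoxy)-2,2-dimethyl-2H-chromene | COCOc1ccc(OC)c2OC(C)(C)C=Cc12
A10 | alternative 3 | 2-isocyano-2,4,4-trimethylpentane | [C-]#[N+]C(C)(C)CC(C)(C)C
A11 | alternative 3 | 4-methoxybenzoyl chloride | COc1ccc(C(Cl)=O)cc1
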